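Slowness is what you read first: the west run needs 15.0 d to read 13.5 % of product, and the south-west run reads 13.4 % after 1.67 d. These are the runs and the questions.

| setting | west | south-west | dusk | midnight |
|---|---|---|---|---|
| solid substrate | 1.5 M | 1.5 M | 2.2 M | 2.2 M |
| temperature | 20 °C | 35 °C | 25 °C | 45 °C |
| remark | run made earlier | run made earlier |  |  |
| time |  |  | 30 d | 10 d |

- west (time / d: product / %, solid substrate / %): 2.50: 2.9, 24.1; 8.00: 11.5, 0; 15.0: 13.5, 0.5; 20.0: 13.7, 0.4; 30.0: 17.0, 0.2
- south-west (time / d: product / %, solid substrate / %): 1.67: 13.4, 0; 5.00: 23.9, 0; 10.0: 32.3, 0.6; 12.0: 34.7, 0; 20.0: 41.1, 0.6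

(each reading ± 0.5 percentage points)

1. which of the two ends with the higher amount of product, in percent of the solid substrate charged ("neither" if they lie within 2 percentage points) (dusk / midnight / neither)
2. product at the end, in percent of the solid substrate charged, dusk
3. product at the end, in percent of the solid substrate charged, midnight

- percent here means solid substrate units held: one homo dimer counts as two
- solid substrate is a solid; its amount is given per volume of the solution
- steps that have been proposed: 2 starting material -> homo dimer; intermediate A <-> intermediate C; starting material -> product; solid substrate <-> starting material; starting material <-> intermediate B; starting material <-> intermediate A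
- at the start none of the solid substrate is in solution
- what has only dissolved of solid substrate counts as not reacted

Treat the two runs as one curve read on two clocks. Call the ratio of the times to equal product at two temperatures the clock factor, f: here 8.98, for the step from 20 °C to 35 °C. Spread evenly over the degrees, the step up to midnight at 45 °C is f raised to 0.667, so the 10 d of midnight become t′ = 43.2 d on the south-west clock. That lies past the last reading, so replace the unread curve by its latest mean rate, 6.4 percentage points in 8.00 d, and midnight comes to 59.7 %. Dusk's 30 d become 6.94 d, and interpolation gives 27.2 %.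

The weak link is f, which rests on one pair of readings. So take a second pair: the south-west run passes the west run's last 17.0 % near 2.81 d, which makes f 10.7 and midnight 63.9 %. Both runs were charged at 1.5 M, not 2.2 M, and I leave that difference unreckoned.

The forecast says 21 % for dusk and 49 % for midnight, so midnight, and calls midnight “essentially finished”. My midnight is higher than its number.

The flask gives 22.7 % for dusk and 61.7 % for midnight, so midnight ends higher.

    2 starting material → homo dimer (k = 0.00340 M⁻¹ h⁻¹, Ea = 75.0 kJ mol⁻¹)
    intermediate A ⇌ intermediate C (K = 1.70, k = 0.0190 h⁻¹, Ea = 102 kJ mol⁻¹, ΔH = −24.0 kJ mol⁻¹)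
    starting material → product (k = 0.00350 h⁻¹, Ea = 109 kJ mol⁻¹)
    solid substrate ⇌ starting material, rate k4*(cs4 - [starting material]) while solid is left; crystals form when [starting material] > cs4 (solubility = 0.750 M, k = 0.100 h⁻¹)
    starting material ⇌ intermediate B (K = 38.0, k = 0.00570 h⁻¹, Ea = 101 kJ mol⁻¹, ΔH = −59.0 kJ mol⁻¹)
    starting material ⇌ intermediate A (K = 1.70, k = 0.0180 h⁻¹, Ea = 112 kJ mol⁻¹, ΔH = −10.0 kJ mol⁻¹)
    (constants at 25 °C)

In midnight at 10.0 d, starting material stands at 1.76 % and is made 0.941 times as fast as it is used up, each step taken net, while from 5.00 d on intermediate B falls from 34.4 % to 24.0 % and product climbs from 46.7 % to 61.7 %. In dusk, from 15.0 d to 30.0 d, intermediate B instead rises from 27.5 % to 34.3 %.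

Now carry f to a neighbour, a flask like midnight kept at 30 °C: its 10.0 d become 4.81 d on the south-west clock, where the reading at 5.00 d is 23.9 %. The flask gives 21.3 %, lower than that reading, just as dusk lies lower than its clock number.

(All runs are calculated on assumed constants.)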